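**Retrosynthetic overview**

- The target is a 1,2-diarylpropan-1-ol: the carbinol carbon C7 carries ring A (3,4-dimethoxyphenyl) and the adjacent methyl-bearing C8 carries ring B (5-allyl-2-hydroxy-3-methoxyphenyl), both S. This vicinal aryl/aryl pattern on a three-carbon chain is the feature the plan rests on.
- The phenol is unmasked last from its 2-(trimethylsilyl)ethoxymethyl (SEM) ether with fluoride, and C7–OH is traced back to a C7–B bond (boronate oxidation with retention).
- Key disconnection: the C7–ring A and C8–ring B bonds are cut together, leading to an (E)-propenylboronic ester with boron on C7, 3,4-dimethoxyphenyllithium and SEM-protected 6-bromoeugenol (conjunctive coupling, anti addition across the E alkene).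
- The boronic ester comes from trans-1-propenylboronic acid and the cis diol made from acenaphthoquinone and MeMgBr ("mac" diol); the bromide comes from eugenol by ortho-bromination and SEM protection.
- No ring is formed at any stage; rings A and B are bought intact as 4-bromoveratrole and eugenol.

Key step: step 5

Assumption: the (Rp,Rp) antipode of the MandyPhos ligand is written in step 5; the antipode required is the one that places palladium on the propenyl face that is Re at C7 and C8, so the (Sp,Sp) ligand is used instead if the sense on this substrate is the reverse.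

**Route**

Step 1
Reactants: 1 eugenol (4-allyl-2-methoxyphenol)
Product: 2 4-allyl-2-bromo-6-methoxyphenol (6-bromoeugenol)
Conditions: NBS (1.0 equiv), i-Pr2NH (0.1 equiv), CH2Cl2, 0 °C, dark
Reagents that add atoms: N-bromosuccinimide, O=C1CCC(=O)N1Br
Why: Amine-catalysed electrophilic aromatic bromination with NBS should go to the only free position ortho to the phenol (para is blocked by the allyl group), and the ionic, cold, light-free conditions should leave the allyl alkene untouched.

Step 2
Reactants: 2 4-allyl-2-bromo-6-methoxyphenol
Product: 3 5-allyl-1-bromo-3-methoxy-2-{[2-(trimethylsilyl)ethoxy]methoxy}benzene (SEM ether of 6-bromoeugenol)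
Conditions: NaH, THF/DMF, 0 °C; then SEMCl, 0 °C to rt
Reagents that add atoms: 2-(trimethylsilyl)ethoxymethyl chloride, C[Si](C)(C)CCOCCl
Why: Williamson-type O-alkylation of the sodium phenoxide with the reactive α-chloro ether should be fast even at this flanked phenol, and SEM is chosen because it can later be removed by fluoride without acid.

Step 3
Reactants: 4 acenaphthoquinone
Product: 5 cis-1,2-dimethylacenaphthene-1,2-diol (meso, 1R,2S)
Conditions: MeMgBr (2.5 equiv), THF, 0 °C to rt; water then aq NH4Cl; recrystallisation
Reagents that add atoms: methylmagnesium bromide, C[Mg]Br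
Why: Double Grignard 1,2-addition to the 1,2-diketone should give the cis diol as the main isomer (second methyl enters anti to the bulky magnesium alkoxide); it is purified by crystallisation, and only the cis isomer can bridge boron in step 4.

Step 4
Reactants: 6 trans-1-propenylboronic acid; 5 cis-1,2-dimethylacenaphthene-1,2-diol
Product: 7 (E)-prop-1-enylboronic ester of diol 5, (E)-propenyl B(mac)
Conditions: MgSO4, CH2Cl2, rt
Reagents that add atoms: none
Why: Dehydrative condensation of a boronic acid with a cis-1,2-diol to the five-membered cyclic boronic ester is driven by the drying agent and leaves the E alkene geometry unchanged.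

Step 5
Reactants: 8 4-bromoveratrole; 7 (E)-propenyl B(mac); 3 SEM ether of 6-bromoeugenol
Product: 11 B(mac) ester of (1S,2R)-2-(5-allyl-3-methoxy-2-{[2-(trimethylsilyl)ethoxy]methoxy}phenyl)-1-(3,4-dimethoxyphenyl)propylboronic acid, via 3,4-dimethoxyphenyllithium 9 (not isolated), via lithium aryl(propenyl)B(mac) ate complex 10 (not isolated)
Conditions: 8 (1.05 equiv), t-BuLi (2.0 equiv), Et2O, −78 °C; 7 (1.0 equiv) in THF, −78 °C to rt; solvent exchange to THF; 3 (1.1 equiv), Pd(OAc)2 (3 mol%), (Rp,Rp)-1,1'-bis[bis(3,5-dimethylphenyl)phosphino]-2,2'-bis[(S)-α-(dimethylamino)benzyl]ferrocene (MandyPhos, 3.6 mol%), KOTf (2.2 equiv), THF, 60 °C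
Reagents that add atoms: none
Why: Bromine–lithium exchange gives 9, which adds to the boron of 7 to form ate complex 10; oxidative addition of 3 to zerovalent palladium, with KOTf taking up bromide, then gives a cationic divalent arylpalladium that binds the propenyl alkene of 10. The 3,4-dimethoxyphenyl group shifts from boron to C7 on the face opposite to palladium while palladium bonds to C8 (metal-induced 1,2-boronate shift), and reductive elimination with retention makes the C8–ring B bond. The closest known reaction type is the palladium-catalysed enantioselective conjunctive cross-coupling of β-substituted alkenyl B(mac) ate complexes with aryl electrophiles; no ring is closed. The relative configuration of C7 and C8 follows stereospecifically from anti addition of the two aryl groups across the E alkene, which corresponds to the 1S,2R boronate and hence the 7S,8S carbinol, and the absolute configuration is set by the chiral diphosphine, which must place palladium on the alkene face that is Re at both C7 and C8. The step needs the 1,2-shift to outrun direct Suzuki-type transmetalation and needs the allyl group of 3 to stay a spectator; the hindered B(mac) diol on boron and the electron-rich migrating aryl should secure the first, and the much higher nucleophilicity of the borate alkene over the isolated allyl alkene should secure the second.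

Step 6
Reactants: 11 B(mac) boronate
Product: 12 (1S,2S)-2-(5-allyl-3-methoxy-2-{[2-(trimethylsilyl)ethoxy]methoxy}phenyl)-1-(3,4-dimethoxyphenyl)propan-1-ol
Conditions: H2O2 (30% aq), NaOH (3 M aq), THF, 0 °C to rt
Reagents that add atoms: hydrogen peroxide, OO
Why: In this boronate oxidation, hydroperoxide adds to boron and the benzylic carbon migrates from boron to oxygen with retention, so C7–B becomes C7–OH with C8 untouched (the descriptor at C8 changes from R to S only through the priority rules), and the allyl alkene and SEM ether are inert to alkaline peroxide.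

Step 7
Reactants: 12 SEM-protected carbinol
Product: 13 (1S,2S)-2-(5-allyl-2-hydroxy-3-methoxyphenyl)-1-(3,4-dimethoxyphenyl)propan-1-ol (target, CNP0176583.1)
Conditions: TBAF (4 equiv), THF/DMPU, 50 °C; aq NH4Cl work-up
Reagents that add atoms: none
Why: Fluoride attack at silicon fragments the SEM group to the phenoxide, ethene and formaldehyde under non-acidic conditions, so the electron-rich benzylic alcohol should neither ionise nor cyclise onto the phenol, and neither stereocentre is touched.

**Compound list**

1 | eugenol (4-allyl-2-methoxyphenol) | C=CCc1ccc(O)c(OC)c1 | starting material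
2 | 4-allyl-2-bromo-6-methoxyphenol (6-bromoeugenol) | C=CCc1cc(Br)c(O)c(OC)c1 | intermediate
3 | 5-allyl-1-bromo-3-methoxy-2-{[2-(trimethylsilyl)ethoxy]methoxy}benzene | C=CCc1cc(OC)c(OCOCC[Si](C)(C)C)c(Br)c1 | intermediate
4 | acenaphthoquinone | O=C1C(=O)c2cccc3cccc1c23 | starting material
5 | cis-1,2-dimethylacenaphthene-1,2-diol (meso) | O[C@]1(C)c2cccc3cccc(c23)[C@]1(C)O | intermediate
6 | trans-1-propenylboronic acid | C/C=C/B(O)O | starting material
7 | (E)-prop-1-enylboronic ester of diol 5, (E)-propenyl B(mac) | C/C=C/B1O[C@]2(C)c3cccc4cccc(c34)[C@]2(C)O1 | intermediate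
8 | 4-bromoveratrole (4-bromo-1,2-dimethoxybenzene) | COc1ccc(Br)cc1OC | starting material
9 | 3,4-dimethoxyphenyllithium | [Li]c1ccc(OC)c(OC)c1 | intermediate (not isolated)
10 | lithium (3,4-dimethoxyphenyl)[(E)-propenyl]B(mac) ate complex (configuration at boron not defined; either form should converge) | [Li+].C/C=C/[B-]1(c2ccc(OC)c(OC)c2)O[C@]2(C)c3cccc4cccc(c34)[C@]2(C)O1 | intermediate (not isolated)
11 | B(mac) ester of (1S,2R)-2-(5-allyl-3-methoxy-2-{[2-(trimethylsilyl)ethoxy]methoxy}phenyl)-1-(3,4-dimethoxyphenyl)propylboronic acid | C=CCc1cc(OC)c(OCOCC[Si](C)(C)C)c([C@H](C)[C@H](B2O[C@]3(C)c4cccc5cccc(c45)[C@]3(C)O2)c2ccc(OC)c(OC)c2)c1 | intermediate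
12 | (1S,2S)-2-(5-allyl-3-methoxy-2-{[2-(trimethylsilyl)ethoxy]methoxy}phenyl)-1-(3,4-dimethoxyphenyl)propan-1-ol | C=CCc1cc(OC)c(OCOCC[Si](C)(C)C)c([C@H](C)[C@H](O)c2ccc(OC)c(OC)c2)c1 | intermediate
13 | (1S,2S)-2-(5-allyl-2-hydroxy-3-methoxyphenyl)-1-(3,4-dimethoxyphenyl)propan-1-ol | C=CCc1cc(OC)c(O)c([C@H](C)[C@H](O)c2ccc(OC)c(OC)c2)c1 | target

**Step count**

Total: 7 steps. Longest linear sequence: 5 steps (1 → 2 → 3 → 11 → 12 → 13; the branch 4 → 5 → 7 → 11 → 12 → 13 is equally long).

**Steps most likely to fail**

Step 5. The 1,2-shift may be overtaken by direct transmetalation of the ate complex (Suzuki-type transfer of the aryl or propenyl group). Turnover may also be slowed by the ortho SEM-oxy group chelating the cationic palladium, or facial selectivity may be insufficient. The fallback sets out from 3 and builds the same two bonds through a ketone. Palladium-catalysed ketone α-arylation of commercial 1-(3,4-dimethoxyphenyl)propan-1-one with 3 (Pd2(dba)3, XPhos, NaOt-Bu, toluene, 80 °C) should give racemic 2-(5-allyl-3-methoxy-2-{[2-(trimethylsilyl)ethoxy]methoxy}phenyl)-1-(3,4-dimethoxyphenyl)propan-1-one F1. Noyori-type asymmetric transfer hydrogenation under dynamic kinetic resolution (RuCl(p-cymene)[(S,S)-TsDPEN], HCO2H/Et3N, DMF, 40 °C) would then reduce F1 while its α-aryl stereocentre racemises through the enol. The catalyst is expected, by analogy with simple aryl ketones, to set C7 as S. The Felkin–Anh preference (hydride anti to ring B) should make the 8S ketone the fast-reacting enantiomer, so the route comes back at 12.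

Step 1. Bromine transfer to the allyl alkene, or radical allylic bromination, may compete with ring substitution. The fallback sets out from 1 and uses the alkene's own dibromide as its protection. Br2 (2 equiv, CHCl3, 0 °C) should give 2-bromo-4-(2,3-dibromopropyl)-6-methoxyphenol F2 by addition to the alkene plus ortho ring bromination. Zinc dust in AcOH/Et2O at rt would then remove the vicinal dibromide reductively, leaving the aryl bromide, so the route comes back at 2.

Step 7. Fragmentation of the SEM ether at the doubly flanked aryl oxygen may be sluggish, and the heating in basic fluoride then needed could move the allyl double bond into conjugation. The fallback sets out from 2 with a phenol protecting group that falls off during the oxidation. TBSCl and imidazole in DMF should give (4-allyl-2-bromo-6-methoxyphenoxy)(tert-butyl)dimethylsilane F3. F3 would be used in place of 3 under the conditions of step 5 to give the B(mac) ester of (1S,2R)-2-[5-allyl-2-(tert-butyldimethylsilyloxy)-3-methoxyphenyl]-1-(3,4-dimethoxyphenyl)propylboronic acid F4. Treating F4 with H2O2 and aqueous NaOH in THF should oxidise the C7–B bond and hydrolyse the base-labile aryl silyl ether in the same flask, so the route comes back at 13.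

**Further compounds**

F1 | step 5 | 2-(5-allyl-3-methoxy-2-{[2-(trimethylsilyl)ethoxy]methoxy}phenyl)-1-(3,4-dimethoxyphenyl)propan-1-one (racemic) | C=CCc1cc(OC)c(OCOCC[Si](C)(C)C)c(C(C)C(=O)c2ccc(OC)c(OC)c2)c1
F2 | step 1 | 2-bromo-4-(2,3-dibromopropyl)-6-methoxyphenol (racemic) | COc1cc(CC(Br)CBr)cc(Br)c1O
F3 | step 7 | (4-allyl-2-bromo-6-methoxyphenoxy)(tert-butyl)dimethylsilane | C=CCc1cc(OC)c(O[Si](C)(C)C(C)(C)C)c(Br)c1
F4 | step 7 | B(mac) ester of (1S,2R)-2-[5-allyl-2-(tert-butyldimethylsilyloxy)-3-methoxyphenyl]-1-(3,4-dimethoxyphenyl)propylboronic acid | C=CCc1cc(OC)c(O[Si](C)(C)C(C)(C)C)c([C@H](C)[C@H](B2O[C@]3(C)c4cccc5cccc(c45)[C@]3(C)O2)c2ccc(OC)c(OC)c2)c1
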